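**Plan**
1. Retrosynthesis: the C5–C10 bond is cut first. It is the one bond shared by rings A and B and lies between the methyl-bearing quaternary C10 and the tetrasubstituted C4=C5 alkene, which is what remains when a (1(10)E,4E)-germacradiene folds across its ten-membered ring. Next come the C3 ester C–O bond, the C3–C4 ring bond, the C8 acetate and the C7–C8 bond, leaving a C8–C3 aldehyde and a C4–C7/C11–C13 allylic bromide.
2. Forward: the two chains are joined at C7–C8, the ten-membered ring is closed at C3–C4 with CrCl2/NiCl2, C3 is acylated, and rings A and B then form together in one acid-triggered transannular cation–olefin cyclisation.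
3. Stereochemistry: C7 and C8 come from a ligand-controlled, syn-selective chromium-catalysed allylation; C3 from the conformation of the closing ring; C10 from the crossed conformer of the germacradiene; the E alkenes from syn carbo- and hydrometallation of alkynes.

Key step: step 16

Remark: terpenoid numbering (C1–C15) is used for all intermediates; the sense of induction of the chiral ligand in step 10 on this aldehyde is assumed, so the ligand antipode is to be fixed on the first run (Mosher esters of 19); acid 24 is taken as a purchased, geometrically pure compound.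

**Route**

Step 1
Reactants: 1 but-3-yn-1-ol
Product: 2 tert-butyl(but-3-yn-1-yloxy)dimethylsilane
Conditions: TBSCl, imidazole, DMF, 0 °C to rt
Reagents that add atoms: tert-butyldimethylsilyl chloride, CC(C)(C)[Si](C)(C)Cl
Why: Imidazole-promoted silylation protects the alcohol, which would otherwise consume AlMe3 and must stay masked until the C8 aldehyde is needed.

Step 2
Reactants: 2 tert-butyl(but-3-yn-1-yloxy)dimethylsilane; 3 ethylene oxide
Product: 6 (E)-6-[(tert-butyldimethylsilyl)oxy]-4-methylhex-3-en-1-ol, via alkenyldimethylalane 4 (not isolated), via lithium alkenylalanate 5 (not isolated)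
Conditions: AlMe3 (2.5 equiv), Cp2ZrCl2 (0.2 equiv), CH2Cl2, 0 °C to rt; excess AlMe3 removed in vacuo; n-BuLi, hexane/THF, −78 °C; ethylene oxide, −78 to 0 °C; H2O, then aq. potassium sodium tartrate
Reagents that add atoms: trimethylaluminium, C[Al](C)C
Why: Zirconium-catalysed carboalumination (Negishi) adds CH3 and Al syn across the terminal alkyne with the methyl on the internal carbon, and the lithium alanate made from the alkenylalane opens ethylene oxide with retention of geometry, so the 1(10)E alkene, C14 and the C2–C3 unit are set in one flask.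

Step 3
Reactants: 6 (E)-6-[(tert-butyldimethylsilyl)oxy]-4-methylhex-3-en-1-ol
Product: 7 (E)-1-[(tert-butyldimethylsilyl)oxy]-6-[(tert-butyldiphenylsilyl)oxy]-3-methylhex-3-ene
Conditions: TBDPSCl, imidazole, DMF, rt
Reagents that add atoms: tert-butyldiphenylsilyl chloride, CC(C)(C)[Si](Cl)(c1ccccc1)c1ccccc1
Why: Imidazole-promoted silylation puts on the C3 oxygen a TBDPS ether that survives the acid used next to free the C8 hydroxyl.

Step 4
Reactants: 7 (E)-1-[(tert-butyldimethylsilyl)oxy]-6-[(tert-butyldiphenylsilyl)oxy]-3-methylhex-3-ene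
Product: 8 (E)-6-[(tert-butyldiphenylsilyl)oxy]-3-methylhex-3-en-1-ol
Conditions: camphorsulfonic acid (0.1 equiv), MeOH/CH2Cl2, 0 °C
Reagents that add atoms: none
Why: Acid-catalysed methanolysis (selective desilylation) cleaves a primary TBS ether much faster than a primary TBDPS ether.

Step 5
Reactants: 8 (E)-6-[(tert-butyldiphenylsilyl)oxy]-3-methylhex-3-en-1-ol
Product: 9 (E)-6-[(tert-butyldiphenylsilyl)oxy]-3-methylhex-3-enal
Conditions: Dess–Martin periodinane, NaHCO3, CH2Cl2, 0 °C to rt; used at once
Reagents that add atoms: none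
Why: Dess–Martin oxidation under bicarbonate buffer gives the aldehyde without base, so the β,γ-alkene should not move into conjugation if the aldehyde is used directly.

Step 6
Reactants: 10 pent-3-yn-1-ol
Product: 12 (E)-4-iodopent-3-en-1-ol, via alkenylzirconocene chloride 11 (not isolated)
Conditions: Cp2Zr(H)Cl (2.5 equiv), THF, rt to 40 °C; I2, THF, 0 °C
Reagents that add atoms: iodine, II
Why: Hydrozirconation adds Zr–H syn, an excess of the hydride lets the regioisomers settle with zirconium on the less hindered methyl-bearing carbon, and iodinolysis with retention gives the E-2-iodoalkene that becomes C4=C5.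

Step 7
Reactants: 12 (E)-4-iodopent-3-en-1-ol
Product: 13 (E)-4-iodopent-3-enal
Conditions: Dess–Martin periodinane, NaHCO3, CH2Cl2, 0 °C; used at once as a solution
Reagents that add atoms: none
Why: Dess–Martin oxidation is non-basic and fast, which is what a β,γ-unsaturated aldehyde needs to keep its alkene in place.

Step 8
Reactants: 13 (E)-4-iodopent-3-enal; 14 methyl propiolate
Product: 16 methyl (5E)-3-hydroxy-6-iodo-2-methylidenehept-5-enoate (racemic), via vinylalane 15 (not isolated)
Conditions: i-Bu2AlH, N-methylmorpholine N-oxide, THF, 0 °C; methyl propiolate, 0 °C; then 13, 0 °C to rt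
Reagents that add atoms: none
Why: Vinylalumination, in which conjugate hydroalumination of the propiolate gives an α-(methoxycarbonyl)vinylalane that adds to the aldehyde, gives the Morita–Baylis–Hillman-type alcohol without the amine catalyst that could isomerise this aldehyde; the carbinol centre is racemic and is erased in step 9.

Step 9
Reactants: 16 methyl (5E)-3-hydroxy-6-iodo-2-methylidenehept-5-enoate
Product: 17 methyl (2Z,5E)-2-(bromomethyl)-6-iodohepta-2,5-dienoate
Conditions: NBS, Me2S, CH2Cl2, 0 °C to rt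
Reagents that add atoms: N-bromosuccinimide, O=C1CCC(=O)N1Br
Why: Corey–Kim-type activation of the allylic alcohol and attack of bromide with allylic transposition (SN2′) give the thermodynamically favoured (Z)-2-(bromomethyl)alk-2-enoate, and the vinyl iodide is inert.

Step 10
Reactants: 9 (E)-6-[(tert-butyldiphenylsilyl)oxy]-3-methylhex-3-enal; 17 methyl (2Z,5E)-2-(bromomethyl)-6-iodohepta-2,5-dienoate
Product: 19 methyl (3R,4R,6E)-9-[(tert-butyldiphenylsilyl)oxy]-4-hydroxy-3-[(2E)-3-iodobut-2-en-1-yl]-6-methyl-2-methylidenenon-6-enoate, via trimethylsilyl ether 18 (not isolated)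
Conditions: CrCl2 (10 mol %), chiral tridentate 1,8-bis(4-isopropyl-4,5-dihydrooxazol-2-yl)-3,6-diphenyl-9H-carbazole (12 mol %, one enantiomer), Mn powder, i-Pr2NEt, Me3SiCl, THF, 0 °C to rt; then 1 M HCl, THF, 0 °C, brief
Reagents that add atoms: chlorotrimethylsilane, C[Si](C)(C)Cl (its silyl group is held only in 18 and is lost on work-up)
Why: Chromium-catalysed asymmetric Nozaki–Hiyama 2-(alkoxycarbonyl)allylation, in which the allylchromium made from the Z-bromide reacts at its γ-carbon through a closed chair transition state and so gives the syn relationship, while the chiral ligand on chromium directs attack to the Si face of the aldehyde and fixes 8R and with it 7R; without nickel the vinyl iodide does not react.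

Step 11
Reactants: 19 methyl (3R,4R,6E)-9-[(tert-butyldiphenylsilyl)oxy]-4-hydroxy-3-[(2E)-3-iodobut-2-en-1-yl]-6-methyl-2-methylidenenon-6-enoate
Product: 20 methyl (3R,4R,6E)-4-acetoxy-9-[(tert-butyldiphenylsilyl)oxy]-3-[(2E)-3-iodobut-2-en-1-yl]-6-methyl-2-methylidenenon-6-enoate
Conditions: Ac2O, pyridine, DMAP (cat.), CH2Cl2, 0 °C to rt
Reagents that add atoms: acetic anhydride, CC(=O)OC(C)=O
Why: DMAP-catalysed acetylation installs the C8 acetate of the target and removes the γ-hydroxyl before it can lactonise onto the C12 ester.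

Step 12
Reactants: 20 methyl (3R,4R,6E)-4-acetoxy-9-[(tert-butyldiphenylsilyl)oxy]-3-[(2E)-3-iodobut-2-en-1-yl]-6-methyl-2-methylidenenon-6-enoate
Product: 21 methyl (3R,4R,6E)-4-acetoxy-9-hydroxy-3-[(2E)-3-iodobut-2-en-1-yl]-6-methyl-2-methylidenenon-6-enoate
Conditions: HF·pyridine, pyridine, THF, 0 °C to rt
Reagents that add atoms: none
Why: Fluoride cleavage of the silyl ether with pyridine-buffered HF·pyridine frees the C3 hydroxyl and leaves acetate, methyl ester, acrylate and vinyl iodide alone.

Step 13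
Reactants: 21 methyl (3R,4R,6E)-4-acetoxy-9-hydroxy-3-[(2E)-3-iodobut-2-en-1-yl]-6-methyl-2-methylidenenon-6-enoate
Product: 22 methyl (3R,4R,6E)-4-acetoxy-3-[(2E)-3-iodobut-2-en-1-yl]-6-methyl-2-methylidene-9-oxonon-6-enoate
Conditions: Dess–Martin periodinane, NaHCO3, CH2Cl2, 0 °C to rt; used at once
Reagents that add atoms: none
Why: Dess–Martin oxidation under bicarbonate buffer gives the β,γ-unsaturated C3 aldehyde without base-induced alkene migration or loss of acetate.

Step 14
Reactants: 22 methyl (3R,4R,6E)-4-acetoxy-3-[(2E)-3-iodobut-2-en-1-yl]-6-methyl-2-methylidene-9-oxonon-6-enoate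
Product: 23 methyl (3S,7R,8R,1(10)E,4E)-8-acetoxy-3-hydroxygermacra-1(10),4,11(13)-trien-12-oate
Conditions: CrCl2 (8 equiv), NiCl2 (2 mol % of the chromium), degassed DMSO, rt, slow addition of 22 to about 2 mM
Reagents that add atoms: none
Why: Nozaki–Hiyama–Kishi reaction, in which nickel-catalysed insertion into the vinyl iodide with retention of the E geometry, transmetallation to chromium and addition to the aldehyde at high dilution close the ten-membered ring at C3–C4, and addition through the crossed conformer that keeps the C7 side chain pseudo-equatorial with the chromium-bound oxygen turned away from the ring is expected to give the 3S alcohol.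

Step 15
Reactants: 23 methyl (3S,7R,8R,1(10)E,4E)-8-acetoxy-3-hydroxygermacra-1(10),4,11(13)-trien-12-oate; 24 (E)-3-methylpent-2-enoic acid
Product: 25 methyl (3S,7R,8R,1(10)E,4E)-8-acetoxy-3-[(E)-3-methylpent-2-enoyloxy]germacra-1(10),4,11(13)-trien-12-oate
Conditions: 24 (1.5 equiv), DCC, DMAP (0.2 equiv), CH2Cl2, 0 °C to rt
Reagents that add atoms: none
Why: Steglich esterification (carbodiimide activation, DMAP acyl transfer) acylates the secondary allylic alcohol with retention at C3 and, without a stoichiometric amine base, should keep the E-enoate from deconjugating.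

Step 16
Reactants: 25 methyl (3S,7R,8R,1(10)E,4E)-8-acetoxy-3-[(E)-3-methylpent-2-enoyloxy]germacra-1(10),4,11(13)-trien-12-oate
Product: 26 methyl (3S,7R,8R,10R)-8-acetoxy-3-[(E)-3-methylpent-2-enoyloxy]eudesma-4,11(13)-dien-12-oate (CNP0118541.1)
Conditions: p-TsOH·H2O (0.2 equiv), CH2Cl2, 0 °C to rt, until the alkene isomers have converged
Reagents that add atoms: none
Why: The acid protonates the C1=C10 alkene at C1 (Markovnikov), the tertiary C10 cation is captured across the ring by C5 of the C4=C5 alkene to form the C5–C10 bond, and the resulting C4 cation loses H5 to give the tetrasubstituted C4=C5 alkene. The closest known reaction type is the acid-promoted transannular cyclisation of germacra-1(10),4-dienes to eudesmanes. The one new bond closes ring A (C10–C1–C2–C3–C4–C5) in a 6-endo-trig sense and ring B (C5–C6–C7–C8–C9–C10) in a 6-exo-trig sense with respect to the C4=C5 alkene. The only new stereocentre, C10, is set by the ring conformation: in the crossed conformer with both vinylic methyl groups on one face and the C7 acrylate pseudo-equatorial, C5 bonds to the face of C10 that leaves C14 cis to the C7 side chain (10R), while C3, C7 and C8 are not touched. The step needs protonation at C1=C10 and not at C4=C5, which the inductively withdrawing allylic ester at C3 and the electron-poor character of the two enoate alkenes secure, and proton loss towards C5 and not C15 or C3, which reversible protonation favours because the exocyclic and enol-ester isomers can return to the C4 cation while the tetrasubstituted alkene is the thermodynamic sink; the acyloxy group also disfavours a hydride shift from C3.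

**Compound list**
1 | but-3-yn-1-ol | C#CCCO | starting material
2 | tert-butyl(but-3-yn-1-yloxy)dimethylsilane | C#CCCO[Si](C)(C)C(C)(C)C | intermediate
3 | ethylene oxide | C1CO1 | starting material
4 | (E)-[4-(tert-butyldimethylsilyloxy)-2-methylbut-1-en-1-yl]dimethylalane (formed in situ) | C[Al](C)/C=C(\C)CCO[Si](C)(C)C(C)(C)C | intermediate
5 | lithium butyl[(E)-4-(tert-butyldimethylsilyloxy)-2-methylbut-1-en-1-yl]dimethylalanate (formed in situ) | [Li+].CCCC[Al-](C)(C)/C=C(\C)CCO[Si](C)(C)C(C)(C)C | intermediate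
6 | (E)-6-[(tert-butyldimethylsilyl)oxy]-4-methylhex-3-en-1-ol | OCC/C=C(\C)CCO[Si](C)(C)C(C)(C)C | intermediate
7 | (E)-1-[(tert-butyldimethylsilyl)oxy]-6-[(tert-butyldiphenylsilyl)oxy]-3-methylhex-3-ene | CC(C)(C)[Si](C)(C)OCC/C(C)=C/CCO[Si](c1ccccc1)(c1ccccc1)C(C)(C)C | intermediate
8 | (E)-6-[(tert-butyldiphenylsilyl)oxy]-3-methylhex-3-en-1-ol | OCC/C(C)=C/CCO[Si](c1ccccc1)(c1ccccc1)C(C)(C)C | intermediate
9 | (E)-6-[(tert-butyldiphenylsilyl)oxy]-3-methylhex-3-enal | O=CC/C(C)=C/CCO[Si](c1ccccc1)(c1ccccc1)C(C)(C)C | intermediate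
10 | pent-3-yn-1-ol | CC#CCCO | starting material
11 | (E)-pent-3-en-1-ol carrying Cp2ZrCl on C4 and on oxygen (formed in situ) | C/C(=C\CCO[Zr](Cl)(C1C=CC=C1)C1C=CC=C1)[Zr](Cl)(C1C=CC=C1)C1C=CC=C1 | intermediate
12 | (E)-4-iodopent-3-en-1-ol | C/C(I)=C\CCO | intermediate
13 | (E)-4-iodopent-3-enal | C/C(I)=C\CC=O | intermediate
14 | methyl propiolate | C#CC(=O)OC | starting material
15 | [1-(methoxycarbonyl)vinyl]diisobutylalane (formed in situ) | C=C(C(=O)OC)[Al](CC(C)C)CC(C)C | intermediate
16 | methyl (5E)-3-hydroxy-6-iodo-2-methylidenehept-5-enoate (racemic at C3) | C=C(C(=O)OC)C(O)C/C=C(\C)I | intermediate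
17 | methyl (2Z,5E)-2-(bromomethyl)-6-iodohepta-2,5-dienoate | COC(=O)/C(CBr)=C/C/C=C(\C)I | intermediate
18 | methyl (3R,4R,6E)-9-[(tert-butyldiphenylsilyl)oxy]-3-[(2E)-3-iodobut-2-en-1-yl]-6-methyl-2-methylidene-4-[(trimethylsilyl)oxy]non-6-enoate (formed in situ) | C=C(C(=O)OC)[C@@H](C/C=C(\C)I)[C@H](O[Si](C)(C)C)C/C(C)=C/CCO[Si](c1ccccc1)(c1ccccc1)C(C)(C)C | intermediate
19 | methyl (3R,4R,6E)-9-[(tert-butyldiphenylsilyl)oxy]-4-hydroxy-3-[(2E)-3-iodobut-2-en-1-yl]-6-methyl-2-methylidenenon-6-enoate (7R,8R) | C=C(C(=O)OC)[C@@H](C/C=C(\C)I)[C@H](O)C/C(C)=C/CCO[Si](c1ccccc1)(c1ccccc1)C(C)(C)C | intermediate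
20 | methyl (3R,4R,6E)-4-acetoxy-9-[(tert-butyldiphenylsilyl)oxy]-3-[(2E)-3-iodobut-2-en-1-yl]-6-methyl-2-methylidenenon-6-enoate | C=C(C(=O)OC)[C@@H](C/C=C(\C)I)[C@H](OC(C)=O)C/C(C)=C/CCO[Si](c1ccccc1)(c1ccccc1)C(C)(C)C | intermediate
21 | methyl (3R,4R,6E)-4-acetoxy-9-hydroxy-3-[(2E)-3-iodobut-2-en-1-yl]-6-methyl-2-methylidenenon-6-enoate | C=C(C(=O)OC)[C@@H](C/C=C(\C)I)[C@H](OC(C)=O)C/C(C)=C/CCO | intermediate
22 | methyl (3R,4R,6E)-4-acetoxy-3-[(2E)-3-iodobut-2-en-1-yl]-6-methyl-2-methylidene-9-oxonon-6-enoate | C=C(C(=O)OC)[C@@H](C/C=C(\C)I)[C@H](OC(C)=O)C/C(C)=C/CC=O | intermediate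
23 | methyl (3S,7R,8R,1(10)E,4E)-8-acetoxy-3-hydroxygermacra-1(10),4,11(13)-trien-12-oate | C=C(C(=O)OC)[C@H]1C/C=C(C)/[C@@H](O)C/C=C(C)/C[C@H]1OC(C)=O | intermediate
24 | (E)-3-methylpent-2-enoic acid | CC/C(C)=C/C(=O)O | starting material
25 | methyl (3S,7R,8R,1(10)E,4E)-8-acetoxy-3-[(E)-3-methylpent-2-enoyloxy]germacra-1(10),4,11(13)-trien-12-oate | C=C(C(=O)OC)[C@H]1C/C=C(C)/[C@@H](OC(=O)/C=C(\C)CC)C/C=C(C)/C[C@H]1OC(C)=O | intermediate
26 | methyl (3S,7R,8R,10R)-8-acetoxy-3-[(E)-3-methylpent-2-enoyloxy]eudesma-4,11(13)-dien-12-oate (CNP0118541.1) | C=C(C(=O)OC)[C@H]1CC2=C(C)[C@@H](OC(=O)/C=C(\C)CC)CC[C@]2(C)C[C@H]1OC(C)=O | target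

**Step count and risks**
Total steps: 16. Longest linear sequence: 12 (steps 1–5, then 10–16); the bromide branch (steps 6–9) adds 4.

Step 14. The new C3 centre is set only by the conformation of the closing ring, so the aldehyde may be attacked on the wrong face and give the 3R alcohol; closure of the strained ring also competes with intermolecular coupling. Fallback: the closure is run from 22 as before and the whole alcohol fraction, 23 together with its C3 epimer methyl (3R,7R,8R,1(10)E,4E)-8-acetoxy-3-hydroxygermacra-1(10),4,11(13)-trien-12-oate F1, is oxidised with Dess–Martin periodinane/NaHCO3 to the ten-membered enone methyl (7R,8R,1(10)E,4E)-8-acetoxy-3-oxogermacra-1(10),4,11(13)-trien-12-oate F2. CBS reduction of F2 with (R)-2-methyl-CBS-oxazaborolidine and catecholborane in toluene at −78 °C, where the alkenyl side acts as the large group, should give the 3S alcohol under reagent control, and the route is rejoined at 23.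

Step 16. The C4 cation may be intercepted by the carbonyl oxygen of the neighbouring conjugated ester (bridged acyloxonium ion, then hydration or acyl shift), or the acid may isomerise that ester before ring formation is complete. Fallback: the cyclisation is moved in front of the acylation and run with a poorer neighbouring group at C3. From 23, (ClCH2CO)2O and pyridine in CH2Cl2 give methyl (3S,7R,8R,1(10)E,4E)-8-acetoxy-3-(chloroacetoxy)germacra-1(10),4,11(13)-trien-12-oate F3. The same TsOH treatment should cyclise it to methyl (3S,7R,8R,10R)-8-acetoxy-3-(chloroacetoxy)eudesma-4,11(13)-dien-12-oate F4. Thiourea and NaHCO3 in EtOH at 50 °C remove only the chloroacetate and give methyl (3S,7R,8R,10R)-8-acetoxy-3-hydroxyeudesma-4,11(13)-dien-12-oate F5, and Steglich esterification of F5 with 24 (DCC, DMAP) ends at 26.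

Step 10. Facial selectivity at the aldehyde may be low with this γ-substituted, functionalised allyl bromide, which would erode the enantiomeric purity of every later compound. Fallback: the absolute configuration is taken from a late kinetic resolution instead. From 9 and 17, an indium-mediated Barbier allylation (In powder, THF/H2O, rt), which is syn-selective but racemic, gives 19 together with its mirror image methyl (3S,4S,6E)-9-[(tert-butyldiphenylsilyl)oxy]-4-hydroxy-3-[(2E)-3-iodobut-2-en-1-yl]-6-methyl-2-methylidenenon-6-enoate F6. Steps 11 to 14 are run on the racemate, which adds the mirror-image acetate ent-20 F7, alcohol ent-21 F8, aldehyde ent-22 F9 and macrocyclic alcohol ent-23 F10. A Sharpless kinetic resolution of the secondary allylic alcohol (Ti(OiPr)4, D-(−)-diisopropyl tartrate, t-BuOOH, 4 Å sieves, CH2Cl2, −20 °C) should epoxidise the 3R enantiomer to methyl (3R,4S,5S,7S,8S,1(10)E)-8-acetoxy-4,5-epoxy-3-hydroxygermacra-1(10),11(13)-dien-12-oate F11 and leave the 3S enantiomer, so the route is rejoined at 23.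

**Further compounds**
F1 | step 14 | methyl (3R,7R,8R,1(10)E,4E)-8-acetoxy-3-hydroxygermacra-1(10),4,11(13)-trien-12-oate | C=C(C(=O)OC)[C@H]1C/C=C(C)/[C@H](O)C/C=C(C)/C[C@H]1OC(C)=O
F2 | step 14 | methyl (7R,8R,1(10)E,4E)-8-acetoxy-3-oxogermacra-1(10),4,11(13)-trien-12-oate | C=C(C(=O)OC)[C@H]1C/C=C(C)/C(=O)C/C=C(C)/C[C@H]1OC(C)=O
F3 | step 16 | methyl (3S,7R,8R,1(10)E,4E)-8-acetoxy-3-(chloroacetoxy)germacra-1(10),4,11(13)-trien-12-oate | C=C(C(=O)OC)[C@H]1C/C=C(C)/[C@@H](OC(=O)CCl)C/C=C(C)/C[C@H]1OC(C)=O
F4 | step 16 | methyl (3S,7R,8R,10R)-8-acetoxy-3-(chloroacetoxy)eudesma-4,11(13)-dien-12-oate | C=C(C(=O)OC)[C@H]1CC2=C(C)[C@@H](OC(=O)CCl)CC[C@]2(C)C[C@H]1OC(C)=O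
F5 | step 16 | methyl (3S,7R,8R,10R)-8-acetoxy-3-hydroxyeudesma-4,11(13)-dien-12-oate | C=C(C(=O)OC)[C@H]1CC2=C(C)[C@@H](O)CC[C@]2(C)C[C@H]1OC(C)=O
F6 | step 10 | methyl (3S,4S,6E)-9-[(tert-butyldiphenylsilyl)oxy]-4-hydroxy-3-[(2E)-3-iodobut-2-en-1-yl]-6-methyl-2-methylidenenon-6-enoate (ent-19) | C=C(C(=O)OC)[C@H](C/C=C(\C)I)[C@@H](O)C/C(C)=C/CCO[Si](c1ccccc1)(c1ccccc1)C(C)(C)C
F7 | step 10 | methyl (3S,4S,6E)-4-acetoxy-9-[(tert-butyldiphenylsilyl)oxy]-3-[(2E)-3-iodobut-2-en-1-yl]-6-methyl-2-methylidenenon-6-enoate (ent-20) | C=C(C(=O)OC)[C@H](C/C=C(\C)I)[C@@H](OC(C)=O)C/C(C)=C/CCO[Si](c1ccccc1)(c1ccccc1)C(C)(C)C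
F8 | step 10 | methyl (3S,4S,6E)-4-acetoxy-9-hydroxy-3-[(2E)-3-iodobut-2-en-1-yl]-6-methyl-2-methylidenenon-6-enoate (ent-21) | C=C(C(=O)OC)[C@H](C/C=C(\C)I)[C@@H](OC(C)=O)C/C(C)=C/CCO
F9 | step 10 | methyl (3S,4S,6E)-4-acetoxy-3-[(2E)-3-iodobut-2-en-1-yl]-6-methyl-2-methylidene-9-oxonon-6-enoate (ent-22) | C=C(C(=O)OC)[C@H](C/C=C(\C)I)[C@@H](OC(C)=O)C/C(C)=C/CC=O
F10 | step 10 | methyl (3R,7S,8S,1(10)E,4E)-8-acetoxy-3-hydroxygermacra-1(10),4,11(13)-trien-12-oate (ent-23) | C=C(C(=O)OC)[C@@H]1C/C=C(C)/[C@H](O)C/C=C(C)/C[C@@H]1OC(C)=O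
F11 | step 10 | methyl (3R,4S,5S,7S,8S,1(10)E)-8-acetoxy-4,5-epoxy-3-hydroxygermacra-1(10),11(13)-dien-12-oate | C=C(C(=O)OC)[C@@H]1C[C@@H]2O[C@@]2(C)[C@H](O)C/C=C(C)/C[C@@H]1OC(C)=O
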